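Numbering of the target: C1 (CH–aryl), C2 (CH–CH3), C3 (=C–CH3), C4 (=CH), C4a, C8a. Retrosynthetic cuts: first C3–CH3 (cross-coupling of an enol triflate). Then C4 is taken out of the ring (C3–C4 and C4–C4a cut, C3–C4a rejoined), which contracts the carbocycle C1–C2–C3–C4–C4a–C8a to the five-membered ring of a trans-3-aryl-2-methylindan-1-one. After that C2–CH3, C3–C4a (aryl–acyl bond), C1–aryl and the C1=C2 bond of a cinnamamide are cut.
Forward order: the C1–C2–C3 chain is put on a brominated veratrole ring, the pendant ring is added at C1, the five-membered ring closes, C2 is methylated, one carbon atom is inserted to give the six-membered ring, and the last methyl group is coupled on.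
Feature that allows the insertion: C4 is the only atom of this ring with neither a substituent nor a stereocentre. Its neighbour C4a lies para to the C7 methoxy group, so it is an electron-rich aryl carbon that migrates readily from a carbonyl carbon (future C3) to an added CH unit.
Gain from the smaller ring: the indanone has a single enolisable carbon (future C2), next to the C1 stereocentre, whereas the corresponding 2-tetralone would be alkylated at C4.
Stereochemistry: C1 (R) comes from a chiral diene–rhodium catalyst, with a bromine atom keeping the two veratryl groups on C1 different until the ring is closed. C2 (S) comes from substrate control (methylation anti to the C1 aryl group, trans). Neither centre takes part in the later bond changes.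

Key step: step 5

Assumption: (S,S)-Ph-bod* is written for the ligand antipode that delivers the aryl group to the Si face of C3 of enamide 4; if the sense of induction on this acceptor is the opposite one, (R,R)-Ph-bod* is used and nothing else changes.

Step 1
Reactants: 1 2-bromo-4,5-dimethoxybenzaldehyde; 2 diethyl {2-[methoxy(methyl)amino]-2-oxoethyl}phosphonate
Product: 4 (E)-3-(2-bromo-4,5-dimethoxyphenyl)-N-methoxy-N-methylprop-2-enamide, via sodium phosphonate carbanion 3 (not isolated)
Conditions: NaH (1.1 equiv), THF, 0 °C → rt
Reagents that add atoms: none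
Why: Horner–Wadsworth–Emmons olefination with a carbonyl-stabilised phosphonate anion should give the E-alkene, and neither the aryl bromide nor the methyl ethers react with NaH at this temperature.

Step 2
Reactants: 4 (E)-3-(2-bromo-4,5-dimethoxyphenyl)-N-methoxy-N-methylprop-2-enamide; 5 (3,4-dimethoxyphenyl)boronic acid
Product: 6 (3R)-3-(2-bromo-4,5-dimethoxyphenyl)-3-(3,4-dimethoxyphenyl)-N-methoxy-N-methylpropanamide
Conditions: 5 (2 equiv), [RhCl(C2H4)2]2 (2.5 mol %), (S,S)-Ph-bod* (5.5 mol %), aq. KOH (20 mol %), 1,4-dioxane/H2O 10:1, 50 °C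
Reagents that add atoms: none
Why: This is a rhodium-catalysed asymmetric 1,4-addition of an arylboronic acid (Hayashi–Miyaura reaction), established for α,β-unsaturated N-methoxy-N-methylamides, in which the C2-symmetric diene ligand exposes only the Si face of C3 to the aryl–rhodium species and so sets this centre (future C1) as R, while the bromine atom, inert to Rh(I), keeps the two veratryl rings different.

Step 3
Reactants: 6 (3R)-3-(2-bromo-4,5-dimethoxyphenyl)-3-(3,4-dimethoxyphenyl)-N-methoxy-N-methylpropanamide
Product: 9 (3R)-3-(3,4-dimethoxyphenyl)-5,6-dimethoxy-2,3-dihydro-1H-inden-1-one, via aryllithium 7 (not isolated), via chelated lithium hemiaminal 8 (not isolated)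
Conditions: t-BuLi (2.1 equiv), THF, −78 °C; then H2O, −78 °C → rt
Reagents that add atoms: none
Why: In this Parham cyclisation, bromine–lithium exchange at −78 °C should outrun attack on the amide, aryllithium 7 closes the five-membered ring by 5-exo-trig addition to the amide carbonyl group, chelated adduct 8 survives until the quench and so prevents a second addition, and the doubly benzylic stereocentre is not deprotonated at this temperature.

Step 4
Reactants: 9 (3R)-3-(3,4-dimethoxyphenyl)-5,6-dimethoxy-2,3-dihydro-1H-inden-1-one
Product: 11 (2S,3R)-3-(3,4-dimethoxyphenyl)-5,6-dimethoxy-2-methyl-2,3-dihydro-1H-inden-1-one (trans), via lithium enolate 10 (not isolated)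
Conditions: LiHMDS (1.05 equiv), THF, −78 °C; MeI (1.5 equiv), −78 → −20 °C
Reagents that add atoms: iodomethane, CI
Why: In this enolate alkylation the ketone has a single enolisable carbon, and iodomethane should approach the flat enolate 10 from the face opposite to the neighbouring aryl group, which sets C2 as S (trans), the arrangement that is also favoured at equilibrium in the five-membered ring.

Step 5
Reactants: 11 (2S,3R)-3-(3,4-dimethoxyphenyl)-5,6-dimethoxy-2-methyl-2,3-dihydro-1H-inden-1-one
Product: 14 (3S,4R)-4-(3,4-dimethoxyphenyl)-6,7-dimethoxy-3-methyl-3,4-dihydronaphthalen-2(1H)-one, via diazonium betaine 12 (not isolated), via 1-silyl-2-tetralone 13 (not isolated)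
Conditions: TMSCHN2 (2 M in hexanes, 1.5 equiv), BF3·OEt2 (1.5 equiv), CH2Cl2, −78 → −20 °C; then 0.5 M HCl, THF, 0 °C, short contact
Reagents that add atoms: (trimethylsilyl)diazomethane, C[Si](C)(C)C=[N+]=[N-]
Why: BF3 activates the ketone, the nucleophilic diazo carbon adds to C1 of the indanone to give betaine 12, and loss of N2 goes together with a 1,2-shift of the aromatic carbon C7a from C1 to the new carbon, which places that carbon between the arene and the carbonyl group and turns the five-membered ring into the six-membered one. The closest known reaction type is the Lewis-acid-promoted homologation of benzo-fused aryl ketones with TMSCHN2 (Büchner–Curtius–Schlotterbeck/Tiffeneau–Demjanov type), which leads from α- to β-benzocycloalkenones by aryl migration. The six-membered ring is not closed by a cyclisation but by this suprafacial aryl shift through a phenonium-like bridged transition state, so no ring-closure mode in the usual sense applies. No lasting stereocentre is made: the C–Si centre of 13 is erased on protodesilylation, C3 of the indanone is remote from the event, and C2 is the non-migrating α-carbon, which is protected afterwards because 13 and 14 enolise towards the benzylic side. The step needs aryl over alkyl migration and a single insertion: the 5-methoxy group para to C7a makes the arene carbon the better migrating group and the branched C2 is the poorer one in diazoalkane homologations, while the bulky silyl group beside the new carbonyl group of 13 should block a second insertion.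

Step 6
Reactants: 14 (3S,4R)-4-(3,4-dimethoxyphenyl)-6,7-dimethoxy-3-methyl-3,4-dihydronaphthalen-2(1H)-one
Product: 16 (3S,4R)-4-(3,4-dimethoxyphenyl)-6,7-dimethoxy-3-methyl-3,4-dihydronaphthalen-2-yl trifluoromethanesulfonate, via potassium enolate 15 (not isolated)
Conditions: 14 added to KHMDS (1.1 equiv), THF, −78 °C; PhNTf2 (1.2 equiv), −78 → 0 °C; aqueous work-up
Reagents that add atoms: N-phenylbis(trifluoromethanesulfonimide), O=S(=O)(N(c1ccccc1)S(=O)(=O)C(F)(F)F)C(F)(F)F
Why: This is a regioselective enolisation and O-sulfonylation, in which the benzylic C1 methylene group of a 2-tetralone is much more acidic than C3–H, so KHMDS should give only the arene-conjugated enolate 15, whose triflation fixes the double bond at the future C3=C4 position and leaves both stereocentres untouched.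

Step 7
Reactants: 16 (3S,4R)-4-(3,4-dimethoxyphenyl)-6,7-dimethoxy-3-methyl-3,4-dihydronaphthalen-2-yl trifluoromethanesulfonate
Product: 17 (1R,2S)-1-(3,4-dimethoxyphenyl)-6,7-dimethoxy-2,3-dimethyl-1,2-dihydronaphthalene (target)
Conditions: MeZnCl (2 M in THF, 1.5 equiv), Pd(PPh3)4 (5 mol %), THF, rt → 45 °C
Reagents that add atoms: methylzinc chloride, C[Zn]Cl
Why: Negishi cross-coupling of an alkenyl triflate with a methylzinc reagent forms the C3–CH3 bond with retention of the double-bond position under essentially non-basic conditions, so that the doubly benzylic C1–H and the allylic C2–H should not be epimerised and no aromatisation should occur.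

Compound list
1 | 2-bromo-4,5-dimethoxybenzaldehyde | COc1cc(Br)c(C=O)cc1OC | starting material
2 | diethyl {2-[methoxy(methyl)amino]-2-oxoethyl}phosphonate | CCOP(=O)(CC(=O)N(C)OC)OCC | starting material
3 | sodium salt of the carbanion of 2 (not isolated) | CCOP(=O)([CH-]C(=O)N(C)OC)OCC.[Na+] | intermediate
4 | (E)-3-(2-bromo-4,5-dimethoxyphenyl)-N-methoxy-N-methylprop-2-enamide | CON(C)C(=O)/C=C/c1cc(OC)c(OC)cc1Br | intermediate
5 | (3,4-dimethoxyphenyl)boronic acid | COc1ccc(B(O)O)cc1OC | starting material
6 | (3R)-3-(2-bromo-4,5-dimethoxyphenyl)-3-(3,4-dimethoxyphenyl)-N-methoxy-N-methylpropanamide | COc1ccc([C@@H](CC(=O)N(C)OC)c2cc(OC)c(OC)cc2Br)cc1OC | intermediate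
7 | (3R)-3-(3,4-dimethoxyphenyl)-3-(2-lithio-4,5-dimethoxyphenyl)-N-methoxy-N-methylpropanamide (not isolated) | COc1ccc([C@@H](CC(=O)N(C)OC)c2cc(OC)c(OC)cc2[Li])cc1OC | intermediate
8 | lithium (3R)-3-(3,4-dimethoxyphenyl)-5,6-dimethoxy-1-[methoxy(methyl)amino]-2,3-dihydro-1H-inden-1-olate (not isolated) | COc1ccc([C@@H]2c3cc(OC)c(OC)cc3C(O[Li])(N(C)OC)C2)cc1OC | intermediate
9 | (3R)-3-(3,4-dimethoxyphenyl)-5,6-dimethoxy-2,3-dihydro-1H-inden-1-one | COc1ccc([C@@H]2c3cc(OC)c(OC)cc3C(=O)C2)cc1OC | intermediate
10 | lithium enolate of 9 (not isolated) | COc1ccc([C@@H]2c3cc(OC)c(OC)cc3C(O[Li])=C2)cc1OC | intermediate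
11 | (2S,3R)-3-(3,4-dimethoxyphenyl)-5,6-dimethoxy-2-methyl-2,3-dihydro-1H-inden-1-one | COc1ccc([C@@H]2c3cc(OC)c(OC)cc3C(=O)[C@H]2C)cc1OC | intermediate
12 | (2S,3R)-1-[diazonio(trimethylsilyl)methyl]-3-(3,4-dimethoxyphenyl)-5,6-dimethoxy-2-methyl-2,3-dihydro-1H-inden-1-olate, BF3-bound in the flask and drawn without the Lewis acid (not isolated) | COc1ccc([C@@H]2c3cc(OC)c(OC)cc3C([O-])(C([N+]#N)[Si](C)(C)C)[C@H]2C)cc1OC | intermediate
13 | (3S,4R)-4-(3,4-dimethoxyphenyl)-6,7-dimethoxy-3-methyl-1-(trimethylsilyl)-3,4-dihydronaphthalen-2(1H)-one, C1 not defined (not isolated) | COc1ccc([C@@H]2c3cc(OC)c(OC)cc3C([Si](C)(C)C)C(=O)[C@H]2C)cc1OC | intermediate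
14 | (3S,4R)-4-(3,4-dimethoxyphenyl)-6,7-dimethoxy-3-methyl-3,4-dihydronaphthalen-2(1H)-one | COc1ccc([C@@H]2c3cc(OC)c(OC)cc3CC(=O)[C@H]2C)cc1OC | intermediate
15 | potassium enolate of 14, C1=C2 (not isolated) | COc1ccc([C@@H]2c3cc(OC)c(OC)cc3C=C(O[K])[C@H]2C)cc1OC | intermediate
16 | (3S,4R)-4-(3,4-dimethoxyphenyl)-6,7-dimethoxy-3-methyl-3,4-dihydronaphthalen-2-yl trifluoromethanesulfonate | COc1ccc([C@@H]2c3cc(OC)c(OC)cc3C=C(OS(=O)(=O)C(F)(F)F)[C@H]2C)cc1OC | intermediate
17 | (1R,2S)-1-(3,4-dimethoxyphenyl)-6,7-dimethoxy-2,3-dimethyl-1,2-dihydronaphthalene | COc1ccc([C@@H]2c3cc(OC)c(OC)cc3C=C(C)[C@H]2C)cc1OC | target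

Total step count: 7. Longest linear sequence: 7 steps (from 1).

Steps most likely to fail

**Step 5.** The carbonyl group is deactivated by the para methoxy group and flanked by a branched carbon. Addition of the diazoalkane may therefore be slower than its destruction by the Lewis acid, and some migration of C2 instead of the arene carbon may occur.

Fallback, from 11 back to 14: the extra carbon is first put on as an alkene, and the aryl shift is then driven by iodine(III) instead of by loss of nitrogen.
- Wittig methylenation of 11 (Ph3PCH3Br, KOt-Bu, THF) would give (1R,2S)-1-(3,4-dimethoxyphenyl)-5,6-dimethoxy-2-methyl-3-methylidene-2,3-dihydro-1H-indene F1, handled on base-washed supports to avoid migration of the double bond into the ring.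
- Oxidative rearrangement with [hydroxy(tosyloxy)iodo]benzene in 95 % methanol at room temperature would lead to 14. The sequence is iodine(III) addition at the CH2 terminus, methanol at the benzylic carbon, 1,2-aryl shift with loss of iodobenzene, and hydrolysis of the ketal.
- This olefination/oxidative rearrangement sequence is an established way from α- to β-benzocycloalkenones.

**Step 3.** Attack of t-BuLi on the amide, or protonation of the aryllithium by the α-CH2 group, may compete with halogen–lithium exchange and ring closure.

Fallback, from 1 back to 9: the ring is closed by electrophilic acylation, and the bromine atom serves as a blocking group instead of a lithiation handle.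
- Horner–Wadsworth–Emmons reaction of 1 with tert-butyl diethylphosphonoacetate (NaH, THF) would give tert-butyl (E)-3-(2-bromo-4,5-dimethoxyphenyl)prop-2-enoate F2.
- Rhodium-catalysed 1,4-addition of 5 with the antipodal ligand (R,R)-Ph-bod* would give tert-butyl (3S)-3-(2-bromo-4,5-dimethoxyphenyl)-3-(3,4-dimethoxyphenyl)propanoate F3.
- CF3CO2H in CH2Cl2 would free (3S)-3-(2-bromo-4,5-dimethoxyphenyl)-3-(3,4-dimethoxyphenyl)propanoic acid F4.
- P2O5/MeSO3H at room temperature would acylate the unbrominated, more electron-rich ring para to its 3-methoxy group to give (3S)-3-(2-bromo-4,5-dimethoxyphenyl)-5,6-dimethoxy-2,3-dihydro-1H-inden-1-one F5.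
- Hydrogenolysis of the C–Br bond (H2, Pd/C, Et3N, EtOAc) would then give 9.
- The antipodal ligand is needed because the ring now closes onto the other veratryl group, which after loss of bromine inverts the sense of chirality at this carbon.

**Step 4.** Proton exchange between the product and unreacted enolate during the alkylation may lead to double methylation and incomplete conversion.

Fallback, from 9 back to 11: a removable ester makes C2 a carbon with only one acidic hydrogen.
- C-acylation of 9 with dimethyl carbonate (NaH, THF, reflux) would give methyl (3R)-3-(3,4-dimethoxyphenyl)-5,6-dimethoxy-1-oxo-2,3-dihydro-1H-indene-2-carboxylate F6.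
- Methylation (K2CO3, MeI, acetone) would give methyl (3R)-3-(3,4-dimethoxyphenyl)-5,6-dimethoxy-2-methyl-1-oxo-2,3-dihydro-1H-indene-2-carboxylate F7, which cannot be alkylated again.
- Krapcho demethoxycarbonylation (LiCl, wet DMSO, 140 °C) with protonation under equilibrating conditions would give the trans ketone 11.

Further compounds
F1 | step 5 | (1R,2S)-1-(3,4-dimethoxyphenyl)-5,6-dimethoxy-2-methyl-3-methylidene-2,3-dihydro-1H-indene | COc1ccc([C@@H]2c3cc(OC)c(OC)cc3C(=C)[C@H]2C)cc1OC
F2 | step 3 | tert-butyl (E)-3-(2-bromo-4,5-dimethoxyphenyl)prop-2-enoate | COc1cc(Br)c(/C=C/C(=O)OC(C)(C)C)cc1OC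
F3 | step 3 | tert-butyl (3S)-3-(2-bromo-4,5-dimethoxyphenyl)-3-(3,4-dimethoxyphenyl)propanoate | COc1cc(Br)c([C@@H](CC(=O)OC(C)(C)C)c2ccc(OC)c(OC)c2)cc1OC
F4 | step 3 | (3S)-3-(2-bromo-4,5-dimethoxyphenyl)-3-(3,4-dimethoxyphenyl)propanoic acid | COc1cc(Br)c([C@@H](CC(=O)O)c2ccc(OC)c(OC)c2)cc1OC
F5 | step 3 | (3S)-3-(2-bromo-4,5-dimethoxyphenyl)-5,6-dimethoxy-2,3-dihydro-1H-inden-1-one | COc1cc(Br)c([C@@H]2c3cc(OC)c(OC)cc3C(=O)C2)cc1OC
F6 | step 4 | methyl (3R)-3-(3,4-dimethoxyphenyl)-5,6-dimethoxy-1-oxo-2,3-dihydro-1H-indene-2-carboxylate | COc1ccc([C@@H]2c3cc(OC)c(OC)cc3C(=O)C2C(=O)OC)cc1OC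
F7 | step 4 | methyl (3R)-3-(3,4-dimethoxyphenyl)-5,6-dimethoxy-2-methyl-1-oxo-2,3-dihydro-1H-indene-2-carboxylate | COc1ccc([C@@H]2c3cc(OC)c(OC)cc3C(=O)C2(C)C(=O)OC)cc1OC
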